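# Kaempferol 7-O-sulfate by aryne insertion into an arylpropiolic acid and oxa-Michael closure

## Analysis of the target

Kaempferol 7-O-sulfate is a flavonol: a 4H-chromen-4-one (benzo ring A fused to pyranone ring C) with a 4-hydroxyphenyl ring B at C2, hydroxyls at C3, C5 and C4', and a hydrogen sulfate ester on O7. The molecule is flat and has no stereocenter, so the problem is one of regiochemistry and of telling four oxygens apart. The aryl sulfate monoester is the sensitive group: it is a strong acid, it hydrolyses in warm acid, and it turns every intermediate that carries it into a water-soluble salt, so it has to enter late. The 3-hydroxy-enone and the free phenols are oxidisable and chelating, and the 5-OH is tied to the C4 carbonyl by a hydrogen bond, which makes it the least reactive phenol. The difficulty is to expose O7 alone for sulfation while O3 and O4' stay capped, and to bring in O3 at all. The plan rests on ring A: the ether oxygen O1 on C8a and the carbonyl carbon C4 on C4a sit on neighbouring carbons, and C4a is flanked by the oxygen-bearing C5. This is the pattern obtained when an aryne C8a≡C4a with an alkoxy group at C5 takes up an oxygen nucleophile at C8a and an acyl carbon at C4a, the C7 oxygen being a spectator.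

## Retrosynthetic reasoning

**From 20 back to 18.** The last operation should touch only protecting groups, because the aryl sulfate tolerates neither hot acid nor a long sequence after its introduction. The two benzyl–oxygen bonds at O3 and O4' are therefore the final cuts. Hydrogenolysis is neutral and leaves the S–O ester alone, and the sodium salt 19 it produces needs only one equivalent of acid to become 20.

**From 18 back to 16.** The O7–S bond is cut next. In 16 only two hydroxyls are free, and the one at C5 is locked to the C4 carbonyl in the peri position, so an electrophilic sulfur trioxide donor should react at O7 alone. The first-formed pyridinium salt 17 is exchanged to the sodium salt 18 so that no amine reaches the hydrogenation catalyst.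

**From 16 back to 14, through 15.** Two kinds of ether are needed: acetal (MOM) ethers on O5 and O7, removable with dilute acid, and benzyl ethers on O3 and O4', removable with hydrogen. Cutting the two MOM C–O bonds leads to 15, and cutting the O3–benzyl bond leads to flavonol 14, whose only free hydroxyl is the one at C3.

**From 14 back to 12.** The C3–O bond is cut, leaving a C3–H flavone. The acid partner of the key step cannot carry this oxygen, so it is added afterwards. C3–H of 12 is the α-position of a vinylogous ester and the most acidic vinylic hydrogen. Lithiation, borylation to 13 and oxidative carbon-to-oxygen migration place the oxygen there without touching ring A or ring B.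

**From 12 back to 6 and 9, the key disconnection.** Three bonds are cut together: O1–C8a, C4–C4a and O1–C2. Ring A becomes aryne 10, released from 6. Acid 9 supplies ring B, C2, C3 and, through its carboxyl group, both C4 and O1. Insertion gives ynone 11, which closes ring C. Cutting here means that all ring A oxygens come ready-made and already differentiated from O4', and that a four-step fragment and a one-step fragment meet in the step that makes the whole skeleton. The forward reaction has to add the carboxylate to the correct end of an unsymmetrical aryne and then close 6-endo.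

**From 6 back to 1.** The triflate of 6 comes from lithium phenoxide 5, and the C–Si bond of 5 traces back by a retro-Brook silyl shift to the O-silylated bromophenol 4. Cutting O–Si gives 3, cutting C–Br gives 2, and removing the two MOM groups gives compound 1. Because 1 is threefold symmetric, any two hydroxyls can be protected, and either position ortho to the remaining one leads to the same bromide.

**From 9 back to 7 and 8.** The aryl–alkyne bond is cut. Iodide 7 already carries the benzyl ether wanted on O4', and acid 8 brings C2, C3 and C4 at the right oxidation level.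

## Alternatives that were turned down

Alternative 1: Ring C is cut at C3–C4 and at O1–C2.
- Disconnection: C2, C3 and ring B come as the α-benzyloxy ketone 2-(benzyloxy)-1-[4-(benzyloxy)phenyl]ethan-1-one A1. Ring A comes as the ketal-masked salicylate 5,7-bis(methoxymethoxy)-2,2-dimethyl-4H-1,3-benzodioxin-4-one A2, in which C4 is an activated ester and O1 is masked.
- Forward key step: the lithium enolate of A1 is acylated at its α-carbon by the lactone carbonyl of A2, and the ketal carbon leaves as a volatile ketone, freeing the phenoxide. Acid in methanol, added to the same flask, condenses O1 with the C2 carbonyl and strips both MOM groups, giving 3,4'-di-O-benzylkaempferol A3.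
- For: O3 is in place and already benzylated. A3 is the same structure as compound 16, which the chosen route reaches only four steps after its ring closure. On step economy and on the handling of O3 this alternative is the stronger plan.
- Against: the carbonyl of A2 that has to be attacked is an ester deactivated by three donor oxygens and shielded by the neighbouring OMOM group. The β-diketone formed is more acidic than A1, so half of the enolate is consumed as base unless a sacrificial base is added. The free acid from which A2 derives decarboxylates easily, and the hydroxyl next to the lactone carbonyl is chelated and slow to protect.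
- Comparison: the chosen strategy makes C4–C4a by intramolecular acyl transfer to an aryl anion, which is indifferent to the steric and electronic deactivation of a trioxygenated benzoate. It uses the two partners in near-equal amounts, and it passes through flavone 12, from which O3 can still be varied.

Alternative 2: The cuts are C4–C4a, made by Friedel–Crafts acylation, and O1–C2, made one step earlier by opening an epoxide with a phenol.
- Disconnection: the open-chain precursor is the hydroxy acid (2R,3R)-3-(3,5-dimethoxyphenoxy)-2-hydroxy-3-(4-methoxyphenyl)propanoic acid A4, in which O1–C2 already exists.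
- Forward key step: the carboxyl group of A4 is turned into a mixed trifluoroacetic anhydride, and the acyl carbon then attacks the phenoxy ring ortho to the ether oxygen. This closes ring C as the dihydroflavonol (2R,3R)-3-hydroxy-5,7-dimethoxy-2-(4-methoxyphenyl)chroman-4-one A5.
- For: the ring of A4 that is acylated is very electron-rich and its two ortho positions are equivalent, so no regiochemical question arises. O3 is present from the start, no aryne precursor or transition metal is needed, and both stereocenters of A5 are controlled, which is a real asset for a dihydroflavonol.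
- Against: the target has no stereocenter, so the C2/C3 configuration of A5 is erased by a further dehydrogenation step. The three methyl ethers are the wrong masks: O5 can be freed selectively through chelation, but O7 and O4' cannot be told apart, and only O7 may be free for sulfation. Acid-labile acetals on ring A would not survive the strongly acidic acylation medium, which also threatens the ionisable para-alkoxybenzylic C–O ether of A4.
- Comparison: A5 stands further from the target than 12, both in oxidation level and in differentiation of the oxygens. This alternative is stronger in that O3 needs no separate C–H oxidation and the reagents are cheap. The chosen strategy offers instead the orthogonal pair MOM on O5 and O7 and benzyl on O4' from the first step.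

Alternative 3: The O1–C8a bond is cut and formed by nucleophilic aromatic substitution.
- Disconnection: ring C is opened to the racemic, enolisable diketone 2-(benzyloxy)-1-[4-(benzyloxy)phenyl]-3-(2,4,6-trifluorophenyl)propane-1,3-dione A6, whose trifluorophenyl group becomes ring A.
- Forward key step: K2CO3 in DMF converts A6 into its enolate, whose oxygen displaces one of the two equivalent ortho fluorides activated by the aroyl carbonyl. Ring C closes to 3-(benzyloxy)-2-[4-(benzyloxy)phenyl]-5,7-difluoro-4H-chromen-4-one A7.
- For: the closure of A6 is an addition–elimination with no regiochemical ambiguity, O3 is benzylated from the start, and the conditions are mild and cheap. As a ring-forming step it is probably more dependable than the aryne step of the chosen route.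
- Against: A7 carries fluorine at C5 and C7 where the target has oxygen. Two further substitutions by oxygen nucleophiles are needed, and they must be distinguished, since O7 becomes the sulfate and O5 a free phenol. C7 and C5 of A7 are both activated by the C4 carbonyl, the first alkoxy group slows the second substitution, and each oxygen must enter as a masked hydroxide removable beside benzyl ethers.
- Comparison: what A6 saves in the closure is paid back after A7 in several steps of uncertain regiochemistry. In the chosen strategy all ring A oxygens come from compound 1 and are never exchanged.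

Key step: step 6

Remark on the chemistry: the target is taken as the free hydrogen sulfate as drawn. The sulfated intermediates are carried as sodium salts and the acid form is released only in the last operation, in the cold, because aryl hydrogen sulfates hydrolyse in warm acid.

## Route

Step 1
Reactants: 1 phloroglucinol
Product: 2 3,5-bis(methoxymethoxy)phenol
Conditions: MOMCl (2.0 equiv), iPr2NEt (2.2 equiv), DMF, 0 °C → rt; chromatography
Reagents that add atoms: chloromethyl methyl ether (MOMCl), COCCl
Why: O-alkylation of the phenoxide by the α-chloro ether (acetal formation). The three hydroxyls are equivalent, so the bis-ether should be the main component of a statistical mixture; it is separated from mono- and tris-ether, and the mono-ether can be resubmitted.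

Step 2
Reactants: 2 3,5-bis(methoxymethoxy)phenol
Product: 3 2-bromo-3,5-bis(methoxymethoxy)phenol
Conditions: NBS (1.0 equiv), iPr2NH (10 mol%), CH2Cl2, −78 °C → 0 °C
Reagents that add atoms: N-bromosuccinimide, O=C1CCC(=O)N1Br
Why: Electrophilic aromatic bromination in its amine-mediated, ortho-selective form: the N-bromoamine is hydrogen-bonded to the phenol and delivers bromine to the ortho carbon, which is also less hindered than C4 between the two MOM ethers. C2 and C6 are equivalent, and one equivalent at low temperature should stop at the monobromide.

Step 3
Reactants: 3 2-bromo-3,5-bis(methoxymethoxy)phenol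
Product: 4 [2-bromo-3,5-bis(methoxymethoxy)phenoxy]trimethylsilane
Conditions: (Me3Si)2NH (1.5 equiv), THF, 70 °C; evaporate, use crude
Reagents that add atoms: hexamethyldisilazane, C[Si](C)(C)N[Si](C)(C)C
Why: O-silylation of the phenol by the silazane with loss of ammonia. The neutral conditions keep the MOM acetals, and the moisture-sensitive aryl silyl ether is carried on without chromatography.

Step 4
Reactants: 4 [2-bromo-3,5-bis(methoxymethoxy)phenoxy]trimethylsilane
Product: 6 3,5-bis(methoxymethoxy)-2-(trimethylsilyl)phenyl trifluoromethanesulfonate, via lithium 2-silylphenoxide 5 (not isolated)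
Conditions: n-BuLi (1.1 equiv), THF, −78 °C; then Tf2O (1.2 equiv), −78 °C; cold aq. NaHCO3
Reagents that add atoms: trifluoromethanesulfonic anhydride, O=S(=O)(OS(=O)(=O)C(F)(F)F)C(F)(F)F
Why: Bromine–lithium exchange is faster than ortho-lithiation next to the MOM ethers. The aryllithium takes the silyl group from the neighbouring oxygen (retro-Brook 1,3-shift, driven by the O–Li bond), and phenoxide 5 is then sulfonylated by the anhydride.

Step 5
Reactants: 7 1-(benzyloxy)-4-iodobenzene; 8 propiolic acid (1.2 equiv)
Product: 9 3-[4-(benzyloxy)phenyl]prop-2-ynoic acid
Conditions: Pd(PPh3)4 (2.5 mol%), DBU (2.4 equiv), DMSO, 35 °C; then aq. HCl to pH 2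
Reagents that add atoms: none
Why: Copper-free Sonogashira coupling: oxidative addition of the aryl iodide to zerovalent palladium, then coupling at the alkyne terminus of the amidinium propiolate. The low temperature and the absence of copper should keep the product carboxylate from decarboxylating and coupling a second time.

Step 6
Reactants: 6 3,5-bis(methoxymethoxy)-2-(trimethylsilyl)phenyl trifluoromethanesulfonate (1.3 equiv); 9 3-[4-(benzyloxy)phenyl]prop-2-ynoic acid
Product: 12 2-[4-(benzyloxy)phenyl]-5,7-bis(methoxymethoxy)-4H-chromen-4-one, via 3,5-bis(methoxymethoxy)benzyne 10 (not isolated), via 2-hydroxyaryl ynone 11 (not isolated)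
Conditions: CsF (4 equiv), THF, 125 °C, sealed tube
Reagents that add atoms: none
Why: Fluoride attacks silicon of 6 and expels triflate to give aryne 10, while CsF converts 9 into its caesium carboxylate. The carboxylate oxygen adds to the aryne carbon remote from the flanking MOM ether (future C8a), because the inductively withdrawing 3-alkoxy group distorts the aryne so that this carbon is the more electrophilic and the developing carbanion lies next to the oxygen-bearing carbon (future C4a); the second MOM ether, meta to the attacked carbon, is too remote to override this. The aryl anion then attacks the carboxyl carbon of its own ester through a four-membered alkoxide that opens to the 2-acylphenoxide of 11, a net insertion of the aryne into the C–O bond of the acid; this is the known route from arynes and carboxylic acids to 2-hydroxyaryl ketones and, with alkynoic acids, to chromones and flavones. The phenoxide closes ring C by 6-endo-dig oxa-Michael addition to the β-carbon of the ynone (O1–C2), and the C3 vinyl anion is protonated by the HF/bifluoride formed from the acid. No stereocenter is formed. Three selectivities are needed: the regiochemistry of aryne capture, secured by the 3-OMOM group; acyl transfer in preference to protonation of the aryl anion, favoured by the hot aprotic medium in which the acid is already deprotonated; and 6-endo over 5-exo closure, secured by the polarity of the ynone, whose β-carbon is the only electrophilic alkyne carbon for a free phenoxide. The MOM and benzyl ethers are inert to fluoride and to the weakly basic medium.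

Step 7
Reactants: 12 2-[4-(benzyloxy)phenyl]-5,7-bis(methoxymethoxy)-4H-chromen-4-one
Product: 14 2-[4-(benzyloxy)phenyl]-3-hydroxy-5,7-bis(methoxymethoxy)-4H-chromen-4-one, via flavon-3-yl dimethyl boronate 13 (not isolated)
Conditions: LiN(iPr)2 (1.5 equiv), THF, −78 °C; B(OMe)3 (3 equiv), −78 °C → 0 °C; AcOH, 30% H2O2, 0 °C → rt
Reagents that add atoms: hydrogen peroxide, OO; trimethyl borate, COB(OC)OC (its atoms remain only in the unisolated boronate 13)
Why: C3–H is the α-hydrogen of a vinylogous ester and is removed by the amide base, the lithium being held by the C4 carbonyl and the 5-OMOM oxygens. The vinyllithium is trapped as boronate 13, and peroxide oxidation moves C3 from boron to oxygen (lithiation–borylation–oxidation, a known flavone-to-flavonol conversion). The non-nucleophilic base at −78 °C should leave the MOM-flanked ring A positions and the benzyl ether alone.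

Step 8
Reactants: 14 2-[4-(benzyloxy)phenyl]-3-hydroxy-5,7-bis(methoxymethoxy)-4H-chromen-4-one
Product: 15 3-(benzyloxy)-2-[4-(benzyloxy)phenyl]-5,7-bis(methoxymethoxy)-4H-chromen-4-one
Conditions: BnBr (1.2 equiv), K2CO3 (1.5 equiv), DMF, rt
Reagents that add atoms: benzyl bromide, BrCc1ccccc1
Why: Williamson etherification of the acidic 3-hydroxyl, the only free hydroxyl in 14.

Step 9
Reactants: 15 3-(benzyloxy)-2-[4-(benzyloxy)phenyl]-5,7-bis(methoxymethoxy)-4H-chromen-4-one
Product: 16 3-(benzyloxy)-2-[4-(benzyloxy)phenyl]-5,7-dihydroxy-4H-chromen-4-one
Conditions: 3 M aq. HCl, MeOH/THF, 50 °C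
Reagents that add atoms: none
Why: Acid-catalysed acetal exchange with methanol removes both MOM groups as the volatile dimethyl acetal. Benzyl ethers and the chromenone are stable to dilute acid.

Step 10
Reactants: 16 3-(benzyloxy)-2-[4-(benzyloxy)phenyl]-5,7-dihydroxy-4H-chromen-4-one
Product: 18 sodium 3-(benzyloxy)-2-[4-(benzyloxy)phenyl]-5-hydroxy-4-oxo-4H-chromen-7-yl sulfate, via pyridinium 7-sulfate 17 (not isolated)
Conditions: SO3·pyridine (3 equiv), pyridine, 25–40 °C; aq. NaHCO3; C18 reversed-phase chromatography
Reagents that add atoms: sulfur trioxide–pyridine complex, O=S(=O)([O-])[n+]1ccccc1; NaHCO3, [Na+].OC([O-])=O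
Why: O-sulfonation of a phenol by sulfur trioxide transfer. Only the 7-hydroxyl should react, because the 5-hydroxyl is hydrogen-bonded to the C4 carbonyl and O3 and O4' are benzylated. Exchange to the sodium salt removes pyridine before the hydrogenation.

Step 11
Reactants: 18 sodium 3-(benzyloxy)-2-[4-(benzyloxy)phenyl]-5-hydroxy-4-oxo-4H-chromen-7-yl sulfate
Product: 20 kaempferol 7-O-sulfate, via sodium kaempferol 7-sulfate 19 (not isolated)
Conditions: H2 (1 atm), 10% Pd/C, MeOH/THF/H2O, rt; filter; 0.1 M aq. HCl (1.0 equiv), 0 °C; C18 desalting; lyophilise
Reagents that add atoms: none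
Why: Hydrogenolysis of the two benzyl ethers. The fully oxidised sulfate ester neither poisons the catalyst nor is cleaved, and the chromenone double bond is not reduced at atmospheric pressure. One equivalent of cold mineral acid then gives the hydrogen sulfate, and the sodium chloride is washed out on the reversed phase.

## Compound list

1 | phloroglucinol (benzene-1,3,5-triol) | Oc1cc(O)cc(O)c1 | starting material
2 | 3,5-bis(methoxymethoxy)phenol | COCOc1cc(O)cc(OCOC)c1 | intermediate
3 | 2-bromo-3,5-bis(methoxymethoxy)phenol | COCOc1cc(O)c(Br)c(OCOC)c1 | intermediate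
4 | [2-bromo-3,5-bis(methoxymethoxy)phenoxy]trimethylsilane | COCOc1cc(O[Si](C)(C)C)c(Br)c(OCOC)c1 | intermediate
5 | lithium 3,5-bis(methoxymethoxy)-2-(trimethylsilyl)phenoxide | [Li+].[O-]c1cc(OCOC)cc(OCOC)c1[Si](C)(C)C | intermediate (not isolated)
6 | 3,5-bis(methoxymethoxy)-2-(trimethylsilyl)phenyl trifluoromethanesulfonate | COCOc1cc(OCOC)c([Si](C)(C)C)c(OS(=O)(=O)C(F)(F)F)c1 | intermediate
7 | 1-(benzyloxy)-4-iodobenzene | Ic1ccc(OCc2ccccc2)cc1 | starting material
8 | propiolic acid | C#CC(=O)O | starting material
9 | 3-[4-(benzyloxy)phenyl]prop-2-ynoic acid | OC(=O)C#Cc1ccc(OCc2ccccc2)cc1 | intermediate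
10 | 3,5-bis(methoxymethoxy)benzyne | COCOC1=CC#CC(OCOC)=C1 | intermediate (not isolated)
11 | 3-[4-(benzyloxy)phenyl]-1-[2-hydroxy-4,6-bis(methoxymethoxy)phenyl]prop-2-yn-1-one (present as its caesium phenoxide) | O=C(C#Cc1ccc(OCc2ccccc2)cc1)c1c(O)cc(OCOC)cc1OCOC | intermediate (not isolated)
12 | 2-[4-(benzyloxy)phenyl]-5,7-bis(methoxymethoxy)-4H-chromen-4-one | O=c1cc(-c2ccc(OCc3ccccc3)cc2)oc2cc(OCOC)cc(OCOC)c12 | intermediate
13 | dimethyl {2-[4-(benzyloxy)phenyl]-5,7-bis(methoxymethoxy)-4-oxo-4H-chromen-3-yl}boronate | COB(OC)c1c(-c2ccc(OCc3ccccc3)cc2)oc2cc(OCOC)cc(OCOC)c2c1=O | intermediate (not isolated)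
14 | 2-[4-(benzyloxy)phenyl]-3-hydroxy-5,7-bis(methoxymethoxy)-4H-chromen-4-one | O=c1c(O)c(-c2ccc(OCc3ccccc3)cc2)oc2cc(OCOC)cc(OCOC)c12 | intermediate
15 | 3-(benzyloxy)-2-[4-(benzyloxy)phenyl]-5,7-bis(methoxymethoxy)-4H-chromen-4-one | O=c1c(OCc2ccccc2)c(-c2ccc(OCc3ccccc3)cc2)oc2cc(OCOC)cc(OCOC)c12 | intermediate
16 | 3-(benzyloxy)-2-[4-(benzyloxy)phenyl]-5,7-dihydroxy-4H-chromen-4-one (3,4'-di-O-benzylkaempferol) | O=c1c(OCc2ccccc2)c(-c2ccc(OCc3ccccc3)cc2)oc2cc(O)cc(O)c12 | intermediate
17 | pyridinium 3-(benzyloxy)-2-[4-(benzyloxy)phenyl]-5-hydroxy-4-oxo-4H-chromen-7-yl sulfate | c1cc[nH+]cc1.O=c1c(OCc2ccccc2)c(-c2ccc(OCc3ccccc3)cc2)oc2cc(OS(=O)(=O)[O-])cc(O)c12 | intermediate (not isolated)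
18 | sodium 3-(benzyloxy)-2-[4-(benzyloxy)phenyl]-5-hydroxy-4-oxo-4H-chromen-7-yl sulfate | [Na+].O=c1c(OCc2ccccc2)c(-c2ccc(OCc3ccccc3)cc2)oc2cc(OS(=O)(=O)[O-])cc(O)c12 | intermediate
19 | sodium 3,5-dihydroxy-2-(4-hydroxyphenyl)-4-oxo-4H-chromen-7-yl sulfate (sodium kaempferol 7-sulfate) | [Na+].O=c1c(O)c(-c2ccc(O)cc2)oc2cc(OS(=O)(=O)[O-])cc(O)c12 | intermediate (not isolated)
20 | kaempferol 7-O-sulfate, 3,5-dihydroxy-2-(4-hydroxyphenyl)-4-oxo-4H-chromen-7-yl hydrogen sulfate | O=c1c(O)c(-c2ccc(O)cc2)oc2cc(OS(=O)(=O)O)cc(O)c12 | target

## Step count and risks

Total step count: 11. Longest linear sequence: 10 steps (steps 1–4 and 6–11, from phloroglucinol); step 5 is a one-step branch.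

**Step 6 (key step).**
- What may go wrong: thermal decarboxylation of the arylpropiolate before it meets the aryne; protonation of the aryl anion before acyl transfer, which stops at simple O-arylation; capture of a second aryne by the phenoxide before ring closure.
- Fallback, from 3 and 9, returning at 12: the aryne is replaced by a defined aryllithium.
  - Phenol 3 is silylated with iPr3SiCl and imidazole in DMF to [2-bromo-3,5-bis(methoxymethoxy)phenoxy]tri(propan-2-yl)silane F1.
  - Acid 9 is converted with EDC·HCl, MeNHOMe·HCl and iPr2NEt in CH2Cl2 into 3-[4-(benzyloxy)phenyl]-N-methoxy-N-methylprop-2-ynamide F2.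
  - Bromine–lithium exchange on F1 with n-BuLi in THF at −78 °C, where the bulky silyl group should not migrate, and addition to F2 should give 3-[4-(benzyloxy)phenyl]-1-[2,4-bis(methoxymethoxy)-6-{[tri(propan-2-yl)silyl]oxy}phenyl]prop-2-yn-1-one F3.
  - Bu4NF in THF removes the silyl group of F3, and the phenoxide of 11 so released closes to 12 by the same oxa-Michael addition.

**Step 7 (C3 hydroxylation).**
- What may go wrong: incomplete deprotonation at C3, competing metalation of ring A beside the MOM ethers, or protodeboronation before the oxidation.
- Fallback, from 12, returning at 14: oxygen is delivered electrophilically. Dimethyldioxirane in acetone and CH2Cl2 at 0 °C epoxidises the C2=C3 bond to racemic 2-[4-(benzyloxy)phenyl]-2,3-epoxy-5,7-bis(methoxymethoxy)-2,3-dihydro-4H-chromen-4-one F4. A trace of pyridinium p-toluenesulfonate or silica gel then opens the epoxide of F4 at C2, where the cation is stabilised by O1 and ring B, and loss of the C3 proton gives 14.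

**Step 2 (bromination).**
- What may go wrong: bromination para to the hydroxyl, between the two MOM ethers, or a second bromination of this very electron-rich ring.
- Fallback, from 2, returning at 6: regiochemistry is set by directed metalation.
  - Carbamoylation with Et2NCOCl and K2CO3 in refluxing MeCN gives 3,5-bis(methoxymethoxy)phenyl diethylcarbamate F5.
  - s-BuLi/TMEDA in THF at −78 °C metalates F5 between the carbamate and a MOM ether, the carbamate being the stronger directing group, and Me3SiCl gives 3,5-bis(methoxymethoxy)-2-(trimethylsilyl)phenyl diethylcarbamate F6.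
  - Reductive cleavage of the carbamate of F6 with Cp2Zr(H)Cl in THF at rt gives 3,5-bis(methoxymethoxy)-2-(trimethylsilyl)phenol F7.
  - Tf2O and pyridine in CH2Cl2 at 0 °C convert F7 into 6.

**Step 11 (debenzylation and release of the acid).**
- What may go wrong: slow or incomplete hydrogenolysis of a poorly soluble salt; reduction of the C2=C3 bond on prolonged exposure; hydrolysis of the sulfate when the free acid is concentrated.
- Fallback, from 16, returning at 20: the sulfate is introduced as a neutral, chromatographable diester.
  - 2,2,2-Trichloroethyl chlorosulfate with Et3N and DMAP in THF at 0 °C gives 3-(benzyloxy)-2-[4-(benzyloxy)phenyl]-5-hydroxy-4-oxo-4H-chromen-7-yl 2,2,2-trichloroethyl sulfate F8.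
  - Transfer hydrogenolysis of F8 with 10% Pd/C and HCO2NH4 in MeOH at rt removes both benzyl ethers and the trichloroethyl group in one operation, giving ammonium kaempferol 7-sulfate F9.
  - F9 is acidified and desalted in the cold as in step 11 to give 20. This fallback does not remove the lability of the free acid, which in either case is handled cold and lyophilised at once.

## Further compounds

F1 | step 6 | [2-bromo-3,5-bis(methoxymethoxy)phenoxy]tri(propan-2-yl)silane | COCOc1cc(O[Si](C(C)C)(C(C)C)C(C)C)c(Br)c(OCOC)c1
F2 | step 6 | 3-[4-(benzyloxy)phenyl]-N-methoxy-N-methylprop-2-ynamide | CON(C)C(=O)C#Cc1ccc(OCc2ccccc2)cc1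
F3 | step 6 | 3-[4-(benzyloxy)phenyl]-1-[2,4-bis(methoxymethoxy)-6-{[tri(propan-2-yl)silyl]oxy}phenyl]prop-2-yn-1-one | O=C(C#Cc1ccc(OCc2ccccc2)cc1)c1c(O[Si](C(C)C)(C(C)C)C(C)C)cc(OCOC)cc1OCOC
F4 | step 7 | 2-[4-(benzyloxy)phenyl]-2,3-epoxy-5,7-bis(methoxymethoxy)-2,3-dihydro-4H-chromen-4-one (racemic, cis-fused epoxide) | O=C1C2OC2(c2ccc(OCc3ccccc3)cc2)Oc2cc(OCOC)cc(OCOC)c12
F5 | step 2 | 3,5-bis(methoxymethoxy)phenyl diethylcarbamate | CCN(CC)C(=O)Oc1cc(OCOC)cc(OCOC)c1
F6 | step 2 | 3,5-bis(methoxymethoxy)-2-(trimethylsilyl)phenyl diethylcarbamate | CCN(CC)C(=O)Oc1cc(OCOC)cc(OCOC)c1[Si](C)(C)C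
F7 | step 2 | 3,5-bis(methoxymethoxy)-2-(trimethylsilyl)phenol | Oc1cc(OCOC)cc(OCOC)c1[Si](C)(C)C
F8 | step 11 | 3-(benzyloxy)-2-[4-(benzyloxy)phenyl]-5-hydroxy-4-oxo-4H-chromen-7-yl 2,2,2-trichloroethyl sulfate | O=c1c(OCc2ccccc2)c(-c2ccc(OCc3ccccc3)cc2)oc2cc(OS(=O)(=O)OCC(Cl)(Cl)Cl)cc(O)c12
F9 | step 11 | ammonium 3,5-dihydroxy-2-(4-hydroxyphenyl)-4-oxo-4H-chromen-7-yl sulfate | [NH4+].O=c1c(O)c(-c2ccc(O)cc2)oc2cc(OS(=O)(=O)[O-])cc(O)c12
A1 | alternative 1 | 2-(benzyloxy)-1-[4-(benzyloxy)phenyl]ethan-1-one | O=C(COCc1ccccc1)c1ccc(OCc2ccccc2)cc1
A2 | alternative 1 | 5,7-bis(methoxymethoxy)-2,2-dimethyl-4H-1,3-benzodioxin-4-one | CC1(C)OC(=O)c2c(OCOC)cc(OCOC)cc2O1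
A3 | alternative 1 | 3,4'-di-O-benzylkaempferol, 3-(benzyloxy)-2-[4-(benzyloxy)phenyl]-5,7-dihydroxy-4H-chromen-4-one | O=c1c(OCc2ccccc2)c(-c2ccc(OCc3ccccc3)cc2)oc2cc(O)cc(O)c12
A4 | alternative 2 | (2R,3R)-3-(3,5-dimethoxyphenoxy)-2-hydroxy-3-(4-methoxyphenyl)propanoic acid | O=C(O)[C@H](O)[C@@H](c1ccc(OC)cc1)Oc1cc(OC)cc(OC)c1
A5 | alternative 2 | (2R,3R)-3-hydroxy-5,7-dimethoxy-2-(4-methoxyphenyl)chroman-4-one | O=C1[C@H](O)[C@@H](c2ccc(OC)cc2)Oc2cc(OC)cc(OC)c12
A6 | alternative 3 | 2-(benzyloxy)-1-[4-(benzyloxy)phenyl]-3-(2,4,6-trifluorophenyl)propane-1,3-dione (racemic, enolisable) | O=C(c1ccc(OCc2ccccc2)cc1)C(OCc1ccccc1)C(=O)c1c(F)cc(F)cc1F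
A7 | alternative 3 | 3-(benzyloxy)-2-[4-(benzyloxy)phenyl]-5,7-difluoro-4H-chromen-4-one | O=c1c(OCc2ccccc2)c(-c2ccc(OCc3ccccc3)cc2)oc2cc(F)cc(F)c12
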